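## Analysis of the target

Compound 22 is a depside: two benzene rings joined through an aryl ester, with no stereocentre and no ring fusion. Ring A is the skeleton of methyl orsellinate 9: C1 carries the methyl ester, C2 a hydroxyl hydrogen-bonded to that ester, C6 a methyl group and C4 the acylated oxygen. Ring B is a hexasubstituted benzoyl group: C1' bears the ester carbonyl, C2' a methyl, C3' chlorine, C4' a hydroxyl, C5' a methyl and C6' a hydroxyl. The sensitive groups are the inter-ring aryl ester (an activated ester that phenoxides, alkoxides and amines can cleave or transpose), three free phenols and an aryl chloride that forbids careless hydrogenolysis. The difficulty sits in ring B and its junction. The benzoyl carbon is flanked by two ortho substituents, so acyl transfer to a phenol is slow. A ring B built by aromatic substitution also needs chlorine and the carboxyl placed on two equivalent positions of a dimethylresorcinol, followed by masking of two phenols. The strategy reads ring B as two three-carbon pieces: C4'(OH)–C5'(CH3)–C6'(O) is a 2-methylresorcinol triad, which a ketene carbonyl and the two alkyne carbons of siloxyalkyne 16 can deliver, and C1'–C2'–C3' (ester, methyl, chlorine) is the backbone of diazo ketoester 12. Because the ester of 12 is already the ring A aryl ester, the inter-ring bond is made on an unhindered acyl carbon before ring B exists.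

## Retrosynthetic reasoning

**22 from 21.** The last bond cut is the O–Si bond on the C6' oxygen. This silyl group is not an added protecting group; it is the form in which that oxygen arrives from the alkyne. Its removal is therefore the only deprotection of the route. The forward step must free the phenol under non-basic conditions so that the depside ester is untouched.

**21 from 12 and 16.** Ring B is opened along C4'–C5', C6'–C1' and C3'–C4'. These cuts are chosen because they leave every ring carbon attached to its own substituent: C5' (methyl) and C6' (siloxy) are the two carbons of 16, C4' is a ketene carbonyl, C1' is the diazo carbon with the aryl ester, and C2'/C3' are the methyl- and chlorine-bearing carbons of the vinyl group. What is gained is a hexasubstituted ring with chlorine and the crowded ester in place, with no electrophilic substitution and no hindered acylation. The forward reaction must pass through ketene 17, cyclobutenone 18, dienylketene 19 and dienone 20 in one operation.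

**12 from 11.** The C=N2 unit is removed to leave the active methylene of β-ketoester 11. Diazo transfer is the standard way to install it, and the product no longer has an acidic C–H.

**11 from 8 and 9.** The aryl ester C–O bond is cut so that ring A comes unchanged from 9. The acyl partner is acylketene 10, released thermally from 8 under neutral conditions. The forward step must distinguish the free C4 hydroxyl of 9 from the chelated C2 hydroxyl.

**8 from 5 and 6.** The bond between the ketone carbon and the malonyl carbon is cut. It is formed by C-acylation of 6 with acid chloride 7, made from acid 5 and used without isolation.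

**5 from 3, and 3 from 1.** The C2'=C3' alkene with its chlorine is traced to dichloromethyl malonate 3, which loses one carboxyl and one chloride through dicarboxylate 4. The C–CHCl2 bond is then cut back to 1 through enolate 2. This places the methyl group, the chlorine and the E geometry from a cheap malonate.

**16 from 13.** The siloxyalkyne is traced to ynolate 15 and from there, through enolate 14, to ester 13 by a one-carbon homologation in which the methyl group shifts to the new carbon.

## Alternatives that were turned down

**Alternative 1: carbonylative joining of a ring B iodide to ring A.** Both bonds at the ester carbonyl are cut. The pieces are 1-chloro-3-iodo-4,6-bis(methoxymethoxy)-2,5-dimethylbenzene A1, carbon monoxide A2 and the C4 hydroxyl of 9. In the forward key step a palladium–diphosphine catalyst with an amine base would insert A2 into the C–I bond of A1 and pass the acyl group to 9, giving the bis(methoxymethyl) ether A3 of 22; acid would then remove the acetals.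
- For: it is convergent and uses 9 intact. A1 should come in about three steps from a symmetrical dimethylresorcinol, because its two open positions are equivalent. Every step belongs to a known reaction class.
- Against: the iodide is flanked by two ortho substituents on an electron-rich ring, so oxidative addition is slow. The hindered acyl–palladium species must be captured by a weakly nucleophilic phenol, and hydrodeiodination competes. The mono-chlorination and mono-iodination of a very activated resorcinol depend on stopping cleanly at each stage.
- Comparison: this alternative is stronger on step count and on precedent. The chosen route offers in exchange a ring B whose substituents are fixed by connectivity, no acetal protection, and an ester bond made before it is hindered.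

**Alternative 2: ring A grown on a ring B enol ester.** Ring A is cut at C1–C2 and C5–C6. The pieces are 4-methoxy-4-(trimethylsilyloxy)buta-1,3-dien-2-yl 4,6-bis(benzyloxy)-3-chloro-2,5-dimethylbenzoate A4 and methyl but-2-ynoate A5. Heating would give a [4+2] adduct that aromatises by elimination at the ketene acetal carbon to the dibenzyl ether A6 of 22; debenzylation would follow.
- For: the cycloaddition polarity places the ring A substituents correctly, and the chelated hydroxyl arises from the ketene acetal, so no differentiation of two phenols is needed. On that point it is stronger than the chosen route.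
- Against: the complete, protected ring B acid must be made first, so the hard part of the molecule is untouched. That hindered acid must then be turned into an enol ester, which is as difficult as making the aryl ester. A4 is prone to acyl and silyl transfer, and A5 is a sluggish dienophile because of its β-methyl group. Ring A, available as 9, is rebuilt at the cost of several steps. The final debenzylation puts the aryl chloride at risk of hydrogenolysis.
- Comparison: the chosen route solves the phenol differentiation by the hydrogen bond already present in 9 and spends its steps on ring B, where they are needed.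

**Alternative 3: biomimetic aldol closure of ring B on the ester.** Ring B is cut at C1'–C2'. The precursor is methyl 2-hydroxy-6-methyl-4-[(4-methyl-3,5,7-trioxooctanoyl)oxy]benzoate A7. Amine base and then acid would add chain C2 to the C7 ketone and dehydrate to the 3'-deschloro depside A8; a late electrophilic chlorination would then be needed at C3'.
- For: no protecting groups, no photochemistry, cheap reagents, and the ester is present before the ring becomes hindered, as in the chosen route. On reagent cost and simplicity of operation it is stronger.
- Against: A7 has three enolisable positions, and its aryl ester is an activated ester. Claisen closure of C6 onto C1 and lactonisation of the C5 enol onto C1 both expel ring A as a phenoxide, and pyrone formation is the usual fate of such triketo esters. Preparing A7 by polyanion acylation is hardly compatible with the aryl ester. The final chlorination must choose C3' of ring B over C3 and C5 of ring A on electronic grounds alone.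
- Comparison: the chosen route concentrates its risk in one step and puts chlorine in by construction; this alternative spreads comparable risk over the cyclisation and the chlorination.

Key step: step 7

Remark on the chemistry: 22 has no stereocentre; the E geometry of the chloroalkene is the only stereochemical element carried, and it is erased when ring B aromatises. The chelated C2 hydroxyl of ring A is assumed to need no protection.

## Route

**Step 1**
Reactants: 1 diethyl methylmalonate
Product: 3 diethyl 2-(dichloromethyl)-2-methylpropanedioate, via sodium enolate 2 (not isolated)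
Conditions: NaH, THF, 0 °C to rt; CHCl3, 50 °C
Reagents that add atoms: chloroform, ClC(Cl)Cl; sodium hydride, [Na+].[H-] (sodium of 2 only)
Why: Enolate 2 deprotonates chloroform reversibly, chloride loss gives dichlorocarbene, and the enolate captures it at carbon; the resulting anion is protonated by chloroform, which carries the chain (haloform dihalomethylation of a malonate enolate). The quaternary product cannot react again.

**Step 2**
Reactants: 3 diethyl 2-(dichloromethyl)-2-methylpropanedioate
Product: 5 (2E)-3-chloro-2-methylprop-2-enoic acid, via dipotassium dicarboxylate 4 (not isolated)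
Conditions: KOH, EtOH–H2O, reflux; then aq. HCl, 0 °C
Reagents that add atoms: potassium hydroxide, [K+].[OH-] (carboxyl oxygen; potassium of 4)
Why: Saponification gives 4, which should fragment by decarboxylative anti-elimination of chloride (Grob-type, the chloro counterpart of the haloform route to β-halomethacrylic acids). The E geometry is set here because the remaining carboxylate and chlorine stay apart in the fragmentation, and the carboxylate shields the chloroacrylate from hydroxide addition.

**Step 3**
Reactants: 5 (2E)-3-chloro-2-methylprop-2-enoic acid; 6 Meldrum's acid (2,2-dimethyl-1,3-dioxane-4,6-dione)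
Product: 8 5-[(2E)-3-chloro-1-hydroxy-2-methylprop-2-en-1-ylidene]-2,2-dimethyl-1,3-dioxane-4,6-dione, via acid chloride 7 (not isolated)
Conditions: (COCl)2, cat. DMF, CH2Cl2, 0 °C to rt, concentrate; then 6, pyridine, CH2Cl2, 0 °C to rt
Reagents that add atoms: oxalyl chloride, ClC(=O)C(Cl)=O (acyl chlorine of 7 only, lost again on the way to 8)
Why: Vilsmeier-catalysed formation of the acid chloride, then C-acylation of Meldrum's acid. The acyl chloride carbon is far more electrophilic than the methyl-shielded β-carbon, so the chloroalkene and its E geometry should be untouched.

**Step 4**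
Reactants: 8 acyl Meldrum's acid from step 3; 9 methyl orsellinate (methyl 2,4-dihydroxy-6-methylbenzoate)
Product: 11 methyl 4-{[(4E)-5-chloro-4-methyl-3-oxopent-4-enoyl]oxy}-2-hydroxy-6-methylbenzoate, via acylketene 10 (not isolated)
Conditions: toluene, 100 °C
Reagents that add atoms: none
Why: Thermal fragmentation of the acyl Meldrum's acid releases acylketene 10, which a phenol O–H captures to give the aryl β-ketoester. The C4 hydroxyl of 9 is free and unhindered whereas the C2 hydroxyl is chelated to the ester and flanked, and the neutral medium spares the β-chlorovinyl ketone.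

**Step 5**
Reactants: 11 aryl β-ketoester from step 4
Product: 12 methyl 4-{[(4E)-5-chloro-2-diazo-4-methyl-3-oxopent-4-enoyl]oxy}-2-hydroxy-6-methylbenzoate
Conditions: p-ABSA, Et3N, MeCN, 0 °C to rt
Reagents that add atoms: 4-acetamidobenzenesulfonyl azide (p-ABSA), CC(=O)Nc1ccc(cc1)S(=O)(=O)N=[N+]=[N-]
Why: Regitz diazo transfer to the most acidic site, the 1,3-dicarbonyl methylene. Triethylamine in acetonitrile should not ionise the chelated phenol appreciably, and the product has no acidic C–H left, so it should be stable once formed.

**Step 6**
Reactants: 13 ethyl acetate
Product: 16 triisopropyl(prop-1-yn-1-yloxy)silane [1-(triisopropylsiloxy)propyne], via dibromo enolate 14 (not isolated), via lithium ynolate 15 (not isolated)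
Conditions: CH2Br2, LiTMP, THF, −78 °C; n-BuLi, −78 °C to rt; TIPSCl, 0 °C to rt
Reagents that add atoms: dibromomethane, BrCBr; chlorotri(propan-2-yl)silane (TIPSCl), CC(C)[Si](Cl)(C(C)C)C(C)C; lithium 2,2,6,6-tetramethylpiperidide, [Li+].CC1(C)CCCC(C)(C)[N-]1 (lithium of 14 and 15 only)
Why: Kowalski ynolate formation: dibromomethyllithium adds to the ester, and collapse and deprotonation give enolate 14. Bromine–lithium exchange then triggers a 1,2-shift of the methyl group to give ynolate 15, which the bulky silyl chloride should silylate on oxygen rather than carbon.

**Step 7**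
Reactants: 12 diazo ketoester from step 5; 16 1-(triisopropylsiloxy)propyne
Product: 21 methyl 4-({3-chloro-4-hydroxy-2,5-dimethyl-6-[(triisopropylsilyl)oxy]benzoyl}oxy)-2-hydroxy-6-methylbenzoate, via vinylketene 17 (not isolated), via vinylcyclobutenone 18 (not isolated), via dienylketene 19 (not isolated), via cyclohexadienone 20 (not isolated)
Conditions: 16 (3 equiv), hν (365 nm), ClCH2CH2Cl (0.02 M), 25 °C; then 80 °C
Reagents that add atoms: none
Why: Proposed new method: irradiation into the long-wavelength band of the diazo ketoester expels N2 and the chlorovinyl group shifts from the ketone carbon to the diazo carbon (Wolff rearrangement), giving the ester-substituted vinylketene 17. Its electrophilic carbonyl carbon is attacked by the methyl-bearing, nucleophilic carbon of 16, and the [2+2] adduct is the 3-siloxy-4-vinylcyclobutenone 18, so that C4'–C5' and C6'–C1' form with the siloxy group next to the ester. On warming, 18 opens by reversible 4π electrocyclic cleavage to dienylketene 19, and only the isomer with the chlorovinyl group turned towards the ketene is drained onward. Ring B closes by 6π electrocyclisation of 19 between the ketene carbon and the CHCl terminus (C3'–C4'), and the 6-chlorocyclohexa-2,4-dienone 20 enolises to the phenol with chlorine retained. The closest known reaction type is the photochemical Wolff variant of the Danheiser benzannulation, in which unsaturated diazo ketones and siloxyalkynes give resorcinol monosilyl ethers; new here are the ester on the diazo carbon and the chlorine on the vinyl terminus. No stereocentre survives, since the quaternary carbon of 18 and the CHCl carbon of 20 become sp2 on aromatisation. The selectivity needed is [2+2] at the ketene C=C over hetero-[4+2] through the ester carbonyl and over capture of 17 by a phenol; the ester carbonyl is a poor heterodiene terminus, the only phenol of 12 is tied up in a hydrogen bond, and excess 16 at high dilution should make the alkyne the fastest trap. The E chlorine points outward in 19, so the closing terminus carries only hydrogen on its inner side.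

**Step 8**
Reactants: 21 silyl ether from step 7
Product: 22 methyl 4-[(3-chloro-4,6-dihydroxy-2,5-dimethylbenzoyl)oxy]-2-hydroxy-6-methylbenzoate (target)
Conditions: HF·pyridine, THF–pyridine, 0 °C to rt
Reagents that add atoms: none
Why: Fluoride-driven cleavage of an aryl silyl ether under acidic, non-nucleophilic conditions. No phenoxide is generated, so the depside ester and the methyl ester should survive, and the aryl chloride is inert.

## Compound list

1 | diethyl methylmalonate | CCOC(=O)C(C)C(=O)OCC | starting material
2 | sodium enolate of diethyl methylmalonate | [Na+].CCOC(=O)[C-](C)C(=O)OCC | intermediate (not isolated)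
3 | diethyl 2-(dichloromethyl)-2-methylpropanedioate | CCOC(=O)C(C)(C(Cl)Cl)C(=O)OCC | intermediate
4 | dipotassium 2-(dichloromethyl)-2-methylpropanedioate | [K+].[K+].[O-]C(=O)C(C)(C(Cl)Cl)C([O-])=O | intermediate (not isolated)
5 | (2E)-3-chloro-2-methylprop-2-enoic acid | OC(=O)/C(C)=C/Cl | intermediate
6 | Meldrum's acid (2,2-dimethyl-1,3-dioxane-4,6-dione) | CC1(C)OC(=O)CC(=O)O1 | starting material
7 | (2E)-3-chloro-2-methylprop-2-enoyl chloride | ClC(=O)/C(C)=C/Cl | intermediate (not isolated)
8 | 5-[(2E)-3-chloro-1-hydroxy-2-methylprop-2-en-1-ylidene]-2,2-dimethyl-1,3-dioxane-4,6-dione | CC1(C)OC(=O)C(=C(O)/C(C)=C/Cl)C(=O)O1 | intermediate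
9 | methyl orsellinate (methyl 2,4-dihydroxy-6-methylbenzoate) | COC(=O)c1c(C)cc(O)cc1O | starting material
10 | (4E)-5-chloro-4-methylpenta-1,4-diene-1,3-dione (acylketene) | O=C=CC(=O)/C(C)=C/Cl | intermediate (not isolated)
11 | methyl 4-{[(4E)-5-chloro-4-methyl-3-oxopent-4-enoyl]oxy}-2-hydroxy-6-methylbenzoate | COC(=O)c1c(C)cc(OC(=O)CC(=O)/C(C)=C/Cl)cc1O | intermediate
12 | methyl 4-{[(4E)-5-chloro-2-diazo-4-methyl-3-oxopent-4-enoyl]oxy}-2-hydroxy-6-methylbenzoate | COC(=O)c1c(C)cc(OC(=O)C(=[N+]=[N-])C(=O)/C(C)=C/Cl)cc1O | intermediate
13 | ethyl acetate | CCOC(C)=O | starting material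
14 | lithium 1,1-dibromoprop-1-en-2-olate | [Li+].[O-]C(C)=C(Br)Br | intermediate (not isolated)
15 | lithium prop-1-yn-1-olate | [Li+].[O-]C#CC | intermediate (not isolated)
16 | triisopropyl(prop-1-yn-1-yloxy)silane | CC#CO[Si](C(C)C)(C(C)C)C(C)C | intermediate
17 | methyl 4-{[(3E)-4-chloro-3-methyl-2-(oxomethylidene)but-3-enoyl]oxy}-2-hydroxy-6-methylbenzoate (vinylketene) | COC(=O)c1c(C)cc(OC(=O)C(=C=O)/C(C)=C/Cl)cc1O | intermediate (not isolated)
18 | racemic methyl 4-({1-[(1E)-1-chloroprop-1-en-2-yl]-3-methyl-4-oxo-2-[(triisopropylsilyl)oxy]cyclobut-2-ene-1-carbonyl}oxy)-2-hydroxy-6-methylbenzoate | COC(=O)c1c(C)cc(OC(=O)C2(/C(C)=C/Cl)C(=O)C(C)=C2O[Si](C(C)C)(C(C)C)C(C)C)cc1O | intermediate (not isolated)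
19 | methyl 4-({(2Z)-2-[(1E)-1-chloroprop-1-en-2-yl]-4-methyl-5-oxo-3-[(triisopropylsilyl)oxy]penta-2,4-dienoyl}oxy)-2-hydroxy-6-methylbenzoate (dienylketene, chlorovinyl group cis to the ketene-bearing carbon) | O=C=C(C)/C(O[Si](C(C)C)(C(C)C)C(C)C)=C(\C(C)=C\Cl)C(=O)Oc1cc(C)c(C(=O)OC)c(O)c1 | intermediate (not isolated)
20 | racemic methyl 4-({3-chloro-2,5-dimethyl-4-oxo-6-[(triisopropylsilyl)oxy]cyclohexa-1,5-diene-1-carbonyl}oxy)-2-hydroxy-6-methylbenzoate | COC(=O)c1c(C)cc(OC(=O)C2=C(C)C(Cl)C(=O)C(C)=C2O[Si](C(C)C)(C(C)C)C(C)C)cc1O | intermediate (not isolated)
21 | methyl 4-({3-chloro-4-hydroxy-2,5-dimethyl-6-[(triisopropylsilyl)oxy]benzoyl}oxy)-2-hydroxy-6-methylbenzoate | COC(=O)c1c(C)cc(OC(=O)c2c(C)c(Cl)c(O)c(C)c2O[Si](C(C)C)(C(C)C)C(C)C)cc1O | intermediate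
22 | methyl 4-[(3-chloro-4,6-dihydroxy-2,5-dimethylbenzoyl)oxy]-2-hydroxy-6-methylbenzoate | COC(=O)c1c(C)cc(OC(=O)c2c(C)c(Cl)c(O)c(C)c2O)cc1O | target

## Step count and risks

Total step count: 8. Longest linear sequence: 7 steps (steps 1 to 5, then 7 and 8); step 6 is a one-step side branch.

**Step 7 (key step, new method).**
- What may go wrong: capture of the ester-substituted ketene through its ester carbonyl in a hetero-[4+2] mode or by a phenolic O–H instead of [2+2] addition at the C=C bond; oxa-6π closure of the dienylketene through the ester carbonyl instead of the vinyl terminus; and photo-Fries cleavage of the aryl ester if shorter wavelengths are needed to drive the Wolff step.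
- Fallback (known chemistry): it sets out from 9 and returns at 22, bypassing 21. Commercial methyl 2,4-dihydroxy-3,6-dimethylbenzoate F1 is chlorinated at its only free ring position with SO2Cl2 to methyl 5-chloro-2,4-dihydroxy-3,6-dimethylbenzoate F2. Both phenols are allylated (allyl bromide, K2CO3, DMF) to methyl 5-chloro-3,6-dimethyl-2,4-bis(prop-2-en-1-yloxy)benzoate F3. The hindered ester is cleaved with KOH in aqueous DMSO to 5-chloro-3,6-dimethyl-2,4-bis(prop-2-en-1-yloxy)benzoic acid F4. F4 is joined to the C4 hydroxyl of 9 through its mixed trifluoroacetic anhydride (TFAA, toluene) to give methyl 4-{[5-chloro-3,6-dimethyl-2,4-bis(prop-2-en-1-yloxy)benzoyl]oxy}-2-hydroxy-6-methylbenzoate F5. Pd(PPh3)4 (zerovalent palladium) with morpholine then removes both allyl groups to give 22.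

**Step 5.**
- What may go wrong: the enolate needed for diazo transfer may instead attack the β-chlorovinyl ketone of a second molecule (vinylic substitution leading to oligomers), or the base may trigger acyl transfer at the aryl β-ketoester.
- Fallback: it sets out from 9 and 7 and returns at 12, so that no enolate is ever formed next to the chlorovinyl ketone. 9 is acylated at its C4 hydroxyl with bromoacetyl bromide (NaHCO3, MeCN) to methyl 4-(2-bromoacetoxy)-2-hydroxy-6-methylbenzoate F6. F6 is converted with N,N'-ditosylhydrazine and DBU into the aryl diazoacetate methyl 4-(2-diazoacetoxy)-2-hydroxy-6-methylbenzoate F7. F7 is C-acylated by acid chloride 7, which has no α-hydrogen, in CH2Cl2 with a hindered pyridine base as acid scavenger; this is the classical, if slow, route to 2-diazo-3-oxo esters.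

**Step 4.**
- What may go wrong: acylketene 10 may be consumed by dimerisation or by addition to the enol of the product faster than the weakly nucleophilic phenol traps it, and some acylation at the chelated C2 hydroxyl may occur.
- Fallback: it sets out from 9, 6 and 5 and returns at 11 without any free ketene. Heating 9 with 6 in toluene opens Meldrum's acid to the aryl hydrogen malonate 3-[3-hydroxy-4-(methoxycarbonyl)-5-methylphenoxy]-3-oxopropanoic acid F8. Acid 5 is activated with 1,1'-carbonyldiimidazole as (2E)-3-chloro-1-(1H-imidazol-1-yl)-2-methylprop-2-en-1-one F9. F8 and F9 are combined with MgCl2 in THF, where magnesium-chelate-controlled C-acylation of the malonate and decarboxylation on acidic work-up give 11.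

**Step 2.**
- What may go wrong: the chloride may be too poor a leaving group for clean decarboxylative elimination, so that simple decarboxylation, incomplete elimination or loss of E selectivity intervenes.
- Fallback: it sets out from 1 and returns at 5. Enolate formation with NaH and reaction with iodoform give diethyl 2-(diiodomethyl)-2-methylpropanedioate F10. KOH in aqueous ethanol converts F10 into (2E)-3-iodo-2-methylprop-2-enoic acid F11 by the well-established iodide version of the same fragmentation. Halogen exchange with monovalent copper chloride CuCl in hot NMP then replaces iodine by chlorine with retention of geometry to give 5.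

## Further compounds

F1 | step 7 | methyl 2,4-dihydroxy-3,6-dimethylbenzoate | COC(=O)c1c(C)cc(O)c(C)c1O
F2 | step 7 | methyl 5-chloro-2,4-dihydroxy-3,6-dimethylbenzoate | COC(=O)c1c(C)c(Cl)c(O)c(C)c1O
F3 | step 7 | methyl 5-chloro-3,6-dimethyl-2,4-bis(prop-2-en-1-yloxy)benzoate | COC(=O)c1c(C)c(Cl)c(OCC=C)c(C)c1OCC=C
F4 | step 7 | 5-chloro-3,6-dimethyl-2,4-bis(prop-2-en-1-yloxy)benzoic acid | OC(=O)c1c(C)c(Cl)c(OCC=C)c(C)c1OCC=C
F5 | step 7 | methyl 4-{[5-chloro-3,6-dimethyl-2,4-bis(prop-2-en-1-yloxy)benzoyl]oxy}-2-hydroxy-6-methylbenzoate | COC(=O)c1c(C)cc(OC(=O)c2c(C)c(Cl)c(OCC=C)c(C)c2OCC=C)cc1O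
F6 | step 5 | methyl 4-(2-bromoacetoxy)-2-hydroxy-6-methylbenzoate | COC(=O)c1c(C)cc(OC(=O)CBr)cc1O
F7 | step 5 | methyl 4-(2-diazoacetoxy)-2-hydroxy-6-methylbenzoate | COC(=O)c1c(C)cc(OC(=O)C=[N+]=[N-])cc1O
F8 | step 4 | 3-[3-hydroxy-4-(methoxycarbonyl)-5-methylphenoxy]-3-oxopropanoic acid | COC(=O)c1c(C)cc(OC(=O)CC(O)=O)cc1O
F9 | step 4 | (2E)-3-chloro-1-(1H-imidazol-1-yl)-2-methylprop-2-en-1-one | O=C(/C(C)=C/Cl)n1ccnc1
F10 | step 2 | diethyl 2-(diiodomethyl)-2-methylpropanedioate | CCOC(=O)C(C)(C(I)I)C(=O)OCC
F11 | step 2 | (2E)-3-iodo-2-methylprop-2-enoic acid | OC(=O)/C(C)=C/I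
A1 | alternative 1 | 1-chloro-3-iodo-4,6-bis(methoxymethoxy)-2,5-dimethylbenzene | Clc1c(C)c(I)c(OCOC)c(C)c1OCOC
A2 | alternative 1 | carbon monoxide | [C-]#[O+]
A3 | alternative 1 | methyl 4-{[3-chloro-4,6-bis(methoxymethoxy)-2,5-dimethylbenzoyl]oxy}-2-hydroxy-6-methylbenzoate | COC(=O)c1c(C)cc(OC(=O)c2c(C)c(Cl)c(OCOC)c(C)c2OCOC)cc1O
A4 | alternative 2 | 4-methoxy-4-(trimethylsilyloxy)buta-1,3-dien-2-yl 4,6-bis(benzyloxy)-3-chloro-2,5-dimethylbenzoate | COC(O[Si](C)(C)C)=CC(=C)OC(=O)c1c(C)c(Cl)c(OCc2ccccc2)c(C)c1OCc1ccccc1
A5 | alternative 2 | methyl but-2-ynoate | CC#CC(=O)OC
A6 | alternative 2 | methyl 4-{[4,6-bis(benzyloxy)-3-chloro-2,5-dimethylbenzoyl]oxy}-2-hydroxy-6-methylbenzoate | COC(=O)c1c(C)cc(OC(=O)c2c(C)c(Cl)c(OCc3ccccc3)c(C)c2OCc4ccccc4)cc1O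
A7 | alternative 3 | methyl 2-hydroxy-6-methyl-4-[(4-methyl-3,5,7-trioxooctanoyl)oxy]benzoate (racemic, enolisable) | COC(=O)c1c(C)cc(OC(=O)CC(=O)C(C)C(=O)CC(C)=O)cc1O
A8 | alternative 3 | methyl 4-[(2,4-dihydroxy-3,6-dimethylbenzoyl)oxy]-2-hydroxy-6-methylbenzoate | COC(=O)c1c(C)cc(OC(=O)c2c(C)cc(O)c(C)c2O)cc1O
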